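**Assumption:** the target SMILES has no stereocentre and no stereogenic double bond. Pebrellin (5,6-dihydroxy-7,8,3',4'-tetramethoxyflavone) is therefore achiral and no enantiomer has to be controlled. The sp3 centres in 12 and 14 are transient and racemic, and both are destroyed on the way to the target.

## Retrosynthetic overview
1. Pebrellin ⇒ 6-benzyloxy-5,7,8,3',4'-pentamethoxyflavone, by 6-O-debenzylation and then chelation-directed 5-O-demethylation.
2. The pyranone ring C is the only ring built and is formed last ⇒ oxidative cyclisation of a 2'-hydroxychalcone.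
3. The chalcone C=C bond ⇒ Claisen–Schmidt aldol condensation of 5-benzyloxy-2-hydroxy-3,4,6-trimethoxyacetophenone with veratraldehyde.
4. The acetophenone ⇒ C-acetylation of 2,3,5-trimethoxyhydroquinone at its only free C–H, then chelation-controlled mono-benzylation.
5. The hydroquinone ⇒ quinone ⇒ 2,3,4,6-tetramethoxyphenol ⇒ (formylation, Baeyer–Villiger) 1,2,3,5-tetramethoxybenzene ⇒ 3,4,5-trimethoxyphenol. Rings A and B are bought.

## Route

**Step 1**
Reactants: 1 3,4,5-trimethoxyphenol
Product: 2 1,2,3,5-tetramethoxybenzene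
Conditions: MeI, K2CO3, acetone, reflux
Reagents that add atoms: iodomethane, CI
Why: Williamson ether synthesis on an unhindered phenoxide, with no competing nucleophilic site.

**Step 2**
Reactants: 2 1,2,3,5-tetramethoxybenzene
Product: 4 2,3,4,6-tetramethoxybenzaldehyde, via aryliminium chloride 3 (not isolated)
Conditions: POCl3, DMF, 0 → 50 °C; then ice–H2O
Reagents that add atoms: N,N-dimethylformamide, CN(C)C=O; water, O
Why: Vilsmeier–Haack formylation, in which the two free ring positions are symmetry-equivalent and strongly activated, so one isomer forms and the deactivated aldehyde does not react again.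

**Step 3**
Reactants: 4 2,3,4,6-tetramethoxybenzaldehyde
Product: 6 2,3,4,6-tetramethoxyphenol, via 2,3,4,6-tetramethoxyphenyl formate 5 (not isolated)
Conditions: mCPBA, CH2Cl2, 0 °C → rt; then MeOH, cat. HCl, rt
Reagents that add atoms: mCPBA, O=C(OO)c1cccc(Cl)c1
Why: Baeyer–Villiger (Dakin-type) oxidation, in which the electron-rich aryl group migrates in preference to H, and acid methanolysis frees the phenol without exposing it to base and air.

**Step 4**
Reactants: 6 2,3,4,6-tetramethoxyphenol
Product: 7 2,3,5-trimethoxy-1,4-benzoquinone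
Conditions: PhI(OAc)2, MeCN–H2O (2:1), 0 °C
Reagents that add atoms: water, O
Why: Hypervalent-iodine oxidative demethylation of a p-methoxyphenol, where water adds at the para carbon and the hemiketal expels MeOH, so the OMe para to the phenol is the one removed.

**Step 5**
Reactants: 7 2,3,5-trimethoxy-1,4-benzoquinone
Product: 8 2,3,5-trimethoxybenzene-1,4-diol (used at once under N2)
Conditions: Na2S2O4, EtOAc–H2O, rt, N2
Reagents that add atoms: none
Why: Dithionite reduction of a quinone to its hydroquinone is fast and leaves the ethers untouched.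

**Step 6**
Reactants: 8 2,3,5-trimethoxybenzene-1,4-diol
Product: 9 1-(2,5-dihydroxy-3,4,6-trimethoxyphenyl)ethanone
Conditions: AcOH, BF3·OEt2, 80 °C, N2; then H2O
Reagents that add atoms: acetic acid, CC(=O)O
Why: BF3-promoted Friedel–Crafts (Nencki/Fries-type) C-acylation can only occur at the single remaining ring C–H, ortho to the less hindered OH, and gives an H-bond-stabilised o-hydroxyaryl ketone.

**Step 7**
Reactants: 9 1-(2,5-dihydroxy-3,4,6-trimethoxyphenyl)ethanone
Product: 10 1-[5-(benzyloxy)-2-hydroxy-3,4,6-trimethoxyphenyl]ethanone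
Conditions: BnBr (1.05 equiv), K2CO3 (1.1 equiv), acetone, reflux, N2
Reagents that add atoms: benzyl bromide, BrCc1ccccc1
Why: Chemoselective Williamson etherification, because the 2-OH is held in a hydrogen bond to the acetyl C=O and only the free 5-OH is alkylated by one equivalent of BnBr.

**Step 8**
Reactants: 10 1-[5-(benzyloxy)-2-hydroxy-3,4,6-trimethoxyphenyl]ethanone; 11 3,4-dimethoxybenzaldehyde (veratraldehyde)
Product: 13 (E)-1-[5-(benzyloxy)-2-hydroxy-3,4,6-trimethoxyphenyl]-3-(3,4-dimethoxyphenyl)prop-2-en-1-one, via β-hydroxy ketone aldol adduct 12 (not isolated)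
Conditions: KOH (50 % aq.), EtOH, rt, 36 h; then dil. HCl
Reagents that add atoms: none
Why: Claisen–Schmidt crossed aldol condensation of a methyl ketone enolate with a non-enolisable aldehyde, in which E1cB dehydration of racemic 12 gives the conjugated E-enone under thermodynamic control.

**Step 9**
Reactants: 13 the (E)-2'-hydroxychalcone
Product: 15 6-(benzyloxy)-5,7,8,3',4'-pentamethoxyflavone, via racemic flavanone 14 (not isolated)
Conditions: I2 (10 mol %), DMSO, 120 °C
Reagents that add atoms: none
Why: I2/DMSO oxidative cyclisation proceeds by oxa-Michael closure through the only free ortho-OH and then α-iodination and HI loss, with DMSO re-oxidising the HI, which fixes the 7,8-dimethoxy orientation and removes the C2 stereocentre.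

**Step 10**
Reactants: 15 6-(benzyloxy)-5,7,8,3',4'-pentamethoxyflavone
Product: 16 6-hydroxy-5,7,8,3',4'-pentamethoxyflavone
Conditions: H2 (1 atm), 10 % Pd/C, EtOAc–MeOH, rt
Reagents that add atoms: none
Why: Catalytic hydrogenolysis of the benzyl aryl ether occurs at 1 atm, where the vinylogous-ester C2=C3 bond of a flavone is not reduced.

**Step 11**
Reactants: 16 6-hydroxy-5,7,8,3',4'-pentamethoxyflavone
Product: 17 pebrellin (5,6-dihydroxy-7,8,3',4'-tetramethoxyflavone)
Conditions: anhydrous AlCl3 (5 equiv), MeCN, 65 °C; then 2 % aq. HCl, 65 °C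
Reagents that add atoms: none
Why: Chelation-directed Lewis-acid ether cleavage, in which Al(III) held by C4=O and the 6-oxygen activates only the peri 5-OMe toward chloride attack, and the conditions are too mild for Wessely–Moser ring opening.

## Compound list
1 | 3,4,5-trimethoxyphenol | COc1cc(O)cc(OC)c1OC | starting material
2 | 1,2,3,5-tetramethoxybenzene | COc1cc(OC)c(OC)c(OC)c1 | intermediate
3 | N,N-dimethyl(2,3,4,6-tetramethoxybenzylidene)iminium chloride | COc1cc(OC)c(C=[N+](C)C)c(OC)c1OC.[Cl-] | intermediate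
4 | 2,3,4,6-tetramethoxybenzaldehyde | COc1cc(OC)c(C=O)c(OC)c1OC | intermediate
5 | 2,3,4,6-tetramethoxyphenyl formate | COc1cc(OC)c(OC=O)c(OC)c1OC | intermediate
6 | 2,3,4,6-tetramethoxyphenol | COc1cc(OC)c(O)c(OC)c1OC | intermediate
7 | 2,3,5-trimethoxy-1,4-benzoquinone | O=C1C=C(OC)C(=O)C(OC)=C1OC | intermediate
8 | 2,3,5-trimethoxybenzene-1,4-diol | COc1cc(O)c(OC)c(OC)c1O | intermediate
9 | 1-(2,5-dihydroxy-3,4,6-trimethoxyphenyl)ethanone | CC(=O)c1c(O)c(OC)c(OC)c(O)c1OC | intermediate
10 | 1-[5-(benzyloxy)-2-hydroxy-3,4,6-trimethoxyphenyl]ethanone | CC(=O)c1c(O)c(OC)c(OC)c(OCc2ccccc2)c1OC | intermediate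
11 | 3,4-dimethoxybenzaldehyde | COc1ccc(C=O)cc1OC | starting material
12 | rac-1-[5-(benzyloxy)-2-hydroxy-3,4,6-trimethoxyphenyl]-3-(3,4-dimethoxyphenyl)-3-hydroxypropan-1-one | COc1ccc(C(O)CC(=O)c2c(O)c(OC)c(OC)c(OCc3ccccc3)c2OC)cc1OC | intermediate
13 | (E)-1-[5-(benzyloxy)-2-hydroxy-3,4,6-trimethoxyphenyl]-3-(3,4-dimethoxyphenyl)prop-2-en-1-one | COc1ccc(/C=C/C(=O)c2c(O)c(OC)c(OC)c(OCc3ccccc3)c2OC)cc1OC | intermediate
14 | rac-6-(benzyloxy)-2-(3,4-dimethoxyphenyl)-5,7,8-trimethoxychroman-4-one | COc1ccc(C2CC(=O)c3c(OC)c(OCc4ccccc4)c(OC)c(OC)c3O2)cc1OC | intermediate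
15 | 6-(benzyloxy)-5,7,8,3',4'-pentamethoxyflavone | COc1ccc(-c2cc(=O)c3c(OC)c(OCc4ccccc4)c(OC)c(OC)c3o2)cc1OC | intermediate
16 | 6-hydroxy-5,7,8,3',4'-pentamethoxyflavone | COc1ccc(-c2cc(=O)c3c(OC)c(O)c(OC)c(OC)c3o2)cc1OC | intermediate
17 | pebrellin, 5,6-dihydroxy-7,8,3',4'-tetramethoxyflavone (achiral) | COc1ccc(-c2cc(=O)c3c(O)c(O)c(OC)c(OC)c3o2)cc1OC | target

## Step count and risks
Total steps: 11. Longest linear sequence: 11 (1 → 17). Veratraldehyde 11 is bought.

**Step 6, C-acetylation of the air-sensitive hydroquinone 8.** The risks are re-oxidation, O-acetylation and loss of the ortho OMe. The fallback reverses the order of acylation and ring oxygenation. It sets out from 2 and comes back at 9.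
- AcCl/AlCl3 in Et2O gives 2,3,4,6-tetramethoxyacetophenone F1.
- In the same flask F1 loses the doubly flanked, carbonyl-chelated ortho methyl and gives 2-hydroxy-3,4,6-trimethoxyacetophenone F2.
- Elbs persulfate oxidation (K2S2O8, aq. KOH, 15–20 °C) attacks the only free position, para to the phenoxide. It gives potassium 3-acetyl-4-hydroxy-2,5,6-trimethoxyphenyl sulfate F3.
- Hot dilute HCl hydrolyses F3 to 9.
- This path is shorter, but the Elbs step is typically modest in yield, so it is kept in reserve.

**Step 9, I2/DMSO oxidative cyclisation.** The risks are HI-induced loss of the benzyl or 5-methyl group and iodination of the electron-rich rings. The fallback brings C2 in at the acid oxidation level, so no oxidant is needed. It sets out from 10 and comes back at 15.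
- The lithium dianion of 10 (LiHMDS, 3.2 equiv, THF, −78 °C) is C-aroylated intermolecularly with 3,4-dimethoxybenzoyl chloride.
- The product is 1-[5-(benzyloxy)-2-hydroxy-3,4,6-trimethoxyphenyl]-3-(3,4-dimethoxyphenyl)propane-1,3-dione F4.
- Cyclodehydration of F4 (TsOH, toluene, reflux) gives 15.

**Step 11, selective 5-O-demethylation next to a free 6-OH.** The risk is that an aluminium 6-phenoxide also directs cleavage of the 7-OMe. The fallback demethylates before debenzylation, so the C4=O/5-OMe pair is the only chelating site. It sets out from 15 and comes back at 17.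
- BCl3 (1.1 equiv, CH2Cl2, −78 → 0 °C) gives 6-(benzyloxy)-5-hydroxy-7,8,3',4'-tetramethoxyflavone F5.
- Hydrogenolysis (H2, Pd/C, EtOAc–MeOH) then gives 17.
- Any benzyl ether lost early in the BCl3 step gives 17 directly.

## Further compounds
F1 | step 6 | 2,3,4,6-tetramethoxyacetophenone | CC(=O)c1c(OC)c(OC)c(OC)cc1OC
F2 | step 6 | 2-hydroxy-3,4,6-trimethoxyacetophenone | CC(=O)c1c(O)c(OC)c(OC)cc1OC
F3 | step 6 | potassium 3-acetyl-4-hydroxy-2,5,6-trimethoxyphenyl sulfate | CC(=O)c1c(O)c(OC)c(OC)c(OS(=O)(=O)[O-])c1OC.[K+]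
F4 | step 9 | 1-[5-(benzyloxy)-2-hydroxy-3,4,6-trimethoxyphenyl]-3-(3,4-dimethoxyphenyl)propane-1,3-dione | COc1ccc(C(=O)CC(=O)c2c(O)c(OC)c(OC)c(OCc3ccccc3)c2OC)cc1OC
F5 | step 11 | 6-(benzyloxy)-5-hydroxy-7,8,3',4'-tetramethoxyflavone | COc1ccc(-c2cc(=O)c3c(O)c(OCc4ccccc4)c(OC)c(OC)c3o2)cc1OC
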